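**Plan** (labdane numbering throughout)
- Retrosynthetic cuts: the C15–O ester; then ring A at C1–C2 and C3–C4 (a two-carbon C2–C3 unit is taken out); then C4–C5 ([3,3] shift); then ring B at C8–C9 and C5–C10 (Diels–Alder); then C9=C10 (cross-metathesis on citronellol).
- Forward order: the chain and C1/C10/C20 come first as an E-enal, ring B is closed on it, C8 is decorated, the C4 unit is attached, ring A is closed, then hydrogenation and esterification.
- Enabling feature: in ring A, C4 is a non-stereogenic gem-dimethyl quaternary carbon and C1, C2, C3 are bare methylenes. A tertiary C4 radical and a C1 formyl group, held trans on C5 and C10 of ring B, can therefore be bridged by C2–C3 in one operation.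
- Stereochemistry: C13 from (S)-citronellol; C9/C10 relative from the E-enal geometry, absolute from the Diels–Alder catalyst; C8 by enolate oxidation anti to the C9 chain; C7 (temporary) by chelation-controlled reduction, relayed to C5 by the suprafacial [3,3] shift; the trans ring fusion follows from C5/C10.

Key step: step 12

Assumption: in step 4 the oxazaborolidinium catalyst antipode that exposes the Si face at the α-carbon of enal 4 (the face required here) is the one used; the sense is to be checked against the formyl C–H···O model.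

**Step 1**
Reactants: 1 (S)-citronellol
Product: 2 benzyl (S)-citronellyl ether
Conditions: NaH, BnBr, Bu4NI (cat.), THF, 0 °C → rt
Reagents that add atoms: benzyl bromide BrCc1ccccc1
Why: Williamson etherification masks the C15 hydroxyl as an ether that should survive every later base and hydride and be removed in the final hydrogenation; C13 is not touched.

**Step 2**
Reactants: 2 benzyl (S)-citronellyl ether; 3 methacrolein
Product: 4 (2E,6S)-8-(benzyloxy)-2,6-dimethyloct-2-enal
Conditions: RuCl2(H2IMes)(=CH-C6H4-2-OiPr) (second-generation Hoveyda–Grubbs catalyst, 5 mol %), methacrolein (excess), CH2Cl2, 40 °C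
Reagents that add atoms: none
Why: Olefin cross-metathesis of the prenyl-type terminus with methacrolein exchanges the isopropylidene unit for the 2-formylpropylidene unit with loss of volatile 2-methylpropene and should give the thermodynamically preferred E-enal, which now carries C1, C10 and C20.

**Step 3**
Reactants: 5 methyl vinyl ketone
Product: 6 2-(triisopropylsilyloxy)buta-1,3-diene
Conditions: iPr3SiOTf, Et3N, Et2O, 0 °C
Reagents that add atoms: triisopropylsilyl trifluoromethanesulfonate CC(C)[Si](OS(=O)(=O)C(F)(F)F)(C(C)C)C(C)C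
Why: Soft enolisation and O-silylation of the methyl ketone gives the acid-tolerant 2-silyloxydiene that supplies C5–C8.

**Step 4**
Reactants: 4 (2E,6S)-8-(benzyloxy)-2,6-dimethyloct-2-enal; 6 2-(triisopropylsilyloxy)buta-1,3-diene
Product: 7 (1S,6S)-6-[(3S)-5-(benzyloxy)-3-methylpentyl]-1-methyl-4-(triisopropylsilyloxy)cyclohex-3-ene-1-carbaldehyde
Conditions: o-tolyl-CBS-oxazaborolidine (20 mol %, antipode giving (1S,6S)-7), HN(SO2CF3)2 (18 mol %), CH2Cl2, −78 → −20 °C
Reagents that add atoms: none
Why: Catalytic enantioselective Diels–Alder reaction of an α-substituted enal activated by a cationic oxazaborolidine closes ring B (C8–C9 and C5–C10) with para orientation; suprafacial addition carries the E geometry into the cis C9-chain/C10-methyl relationship, and the catalyst-bound formyl group exposes one enal face, which sets the absolute configuration of C9 and C10.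

**Step 5**
Reactants: 7 Diels–Alder silyl enol ether
Product: 8 (1R,6S)-6-[(3S)-5-(benzyloxy)-3-methylpentyl]-1-methyl-4-oxocyclohex-2-ene-1-carbaldehyde
Conditions: Pd(OAc)2 (1.2 equiv), DMSO, 50 °C
Reagents that add atoms: none
Why: Saegusa–Ito oxidation of the regiodefined C6=C7 silyl enol ether should place the new double bond at C5=C6 only, giving the C7 enone without touching the quaternary aldehyde.

**Step 6**
Reactants: 8 enone aldehyde
Product: 9 (4R,5S)-5-[(3S)-5-(benzyloxy)-3-methylpentyl]-4-(dimethoxymethyl)-4-methylcyclohex-2-en-1-one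
Conditions: HC(OMe)3, MeOH, PPTS (cat.), rt
Reagents that add atoms: trimethyl orthoformate COC(OC)OC
Why: Acid-catalysed acetalisation is chemoselective for the aldehyde over the conjugated ketone and shields C1 from the enolate, hydride and amide-base steps that follow.

**Step 7**
Reactants: 9 enone acetal
Product: 11 (4S,5S,6S)-5-[(3S)-5-(benzyloxy)-3-methylpentyl]-4-(dimethoxymethyl)-4,6-dimethylcyclohex-2-en-1-one, via lithium enolate 10 (not isolated)
Conditions: LiN(iPr)2, THF, −78 °C; MeI, −78 → −20 °C
Reagents that add atoms: iodomethane CI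
Why: Kinetic α′-enolate alkylation is regiospecific because the γ-carbon (C10) is quaternary, and it installs C17 at C8; the C8 configuration (major epimer drawn, methyl anti to the C9 chain) is erased in step 8.

**Step 8**
Reactants: 11 C8-methyl enone
Product: 13 (4S,5R,6S)-5-[(3S)-5-(benzyloxy)-3-methylpentyl]-4-(dimethoxymethyl)-6-hydroxy-4,6-dimethylcyclohex-2-en-1-one, via potassium enolate 12 (not isolated)
Conditions: KN(SiMe3)2, THF, −78 °C; 2-(phenylsulfonyl)-3-phenyloxaziridine; AcOH quench
Reagents that add atoms: 2-(phenylsulfonyl)-3-phenyloxaziridine O=S(=O)(c1ccccc1)N1OC1c1ccccc1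
Why: Enolate hydroxylation with the Davis oxaziridine should occur on the α face, opposite the adjacent C9 chain and the C10 methyl group (both β), which sets the 8α-hydroxy/8β-methyl carbinol.

**Step 9**
Reactants: 13 α′-hydroxy enone
Product: 14 (1S,2S,5S,6R)-6-[(3S)-5-(benzyloxy)-3-methylpentyl]-5-(dimethoxymethyl)-1,5-dimethylcyclohex-3-ene-1,2-diol
Conditions: Zn(BH4)2, Et2O, −20 → 0 °C
Reagents that add atoms: none
Why: Chelation-controlled 1,2-reduction: zinc bridges the C7 carbonyl and the C8 hydroxyl, and hydride should enter opposite the C8 methyl to give the 7β-allylic alcohol (trans-diol) that will direct the [3,3] shift.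

**Step 10**
Reactants: 14 trans-diol; 15 2-methylpropanoyl chloride
Product: 16 (1S,4S,5R,6S)-5-[(3S)-5-(benzyloxy)-3-methylpentyl]-4-(dimethoxymethyl)-6-hydroxy-4,6-dimethylcyclohex-2-en-1-yl 2-methylpropanoate
Conditions: pyridine, DMAP (cat.), CH2Cl2, 0 °C → rt
Reagents that add atoms: none
Why: DMAP-catalysed acylation should take the secondary allylic hydroxyl only, the tertiary C8 hydroxyl being too hindered to react.

**Step 11**
Reactants: 16 allylic isobutyrate
Product: 19 2-[(1R,4R,5R,6S)-5-[(3S)-5-(benzyloxy)-3-methylpentyl]-6-formyl-4-hydroxy-4,6-dimethylcyclohex-2-en-1-yl]-2-methylpropanoic acid, via bis-silyl ketene acetal 17 (not isolated), via rearranged silyl ester 18 (not isolated)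
Conditions: Me3SiCl, Et3N, LiN(iPr)2 (3 equiv), THF, −78 °C → 65 °C; then AcOH/H2O/THF, rt
Reagents that add atoms: water O
Why: Ireland–Claisen rearrangement: the suprafacial [3,3] shift of the silyl ketene acetal forms C4–C5 on the β face (the face of the 7β C–O bond), which sets C5 and moves the alkene to C6=C7, and the mild acidic work-up cleaves both silyl groups and the acetal without ionising the tertiary allylic alcohol.

**Step 12**
Reactants: 19 formyl acid; 20 vinyltriphenylphosphonium bromide
Product: 22 (1R,2R,4aS,8aS)-1-[(3S)-5-(benzyloxy)-3-methylpentyl]-2,5,5,8a-tetramethyl-1,2,4a,5,6,8a-hexahydronaphthalen-2-ol, via phosphonium ylide 21 (not isolated)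
Conditions: 20 (2 equiv), 4CzIPN (2 mol %), Cs2CO3 (1.5 equiv), degassed MeCN, 450 nm LEDs, rt; then 40 °C
Reagents that add atoms: none
Why: Proposed new method: the caesium carboxylate of 19 is oxidised by photoexcited 4CzIPN and loses CO2 to give the tertiary C4 radical, which adds to the CH2 terminus of 20 (C3–C4 bond); the α-phosphonio radical is reduced by the 4CzIPN radical anion to ylide 21 (radical–polar crossover), and 21 olefinates the C10 formyl group (C1=C2 bond). The closest known reaction type is the visible-light three-component conjunctive olefination of carboxylic acids, vinylphosphonium salts and aldehydes, with the Schweizer annulation as the ionic precedent for ring closure by a tethered ylide. Ring A closes as a six-membered carbocycle by intramolecular Wittig reaction, through a six-ring-fused oxaphosphetane at the aldehyde, which can only give the cis ring alkene. No stereocenter is created, since C4 carries two methyl groups and C1/C2 become sp2; the trans ring fusion is inherited from the trans arrangement of the C5 and C10 substituents installed in steps 4 and 11. The step needs intermolecular radical addition to outrun reversible 3-exo closure onto C6=C7 and hydrogen abstraction, which the excess of the cationic acceptor and the nucleophilic tertiary radical favour, and it needs ylide–carbonyl capture to beat protonation, which the carbonate base and the non-enolisable aldehyde held five bonds away secure.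

**Step 13**
Reactants: 22 bicyclic diene
Product: 23 (1R,2R,4aS,8aS)-1-[(3S)-5-hydroxy-3-methylpentyl]-2,5,5,8a-tetramethyldecahydronaphthalen-2-ol
Conditions: H2 (1 atm), 10% Pd/C, EtOH, rt
Reagents that add atoms: none
Why: Heterogeneous hydrogenation should saturate both disubstituted ring alkenes (C1=C2, C6=C7) and hydrogenolyse the benzyl ether in one operation; no stereocenter is formed, since all four carbons become CH2.

**Step 14**
Reactants: 23 labdane-8α,15-diol; 24 3-phenylpropanoyl chloride
Product: 25 (3S)-5-[(1R,2R,4aS,8aS)-2-hydroxy-2,5,5,8a-tetramethyldecahydronaphthalen-1-yl]-3-methylpentyl 3-phenylpropanoate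
Conditions: 24 (1.05 equiv), pyridine, CH2Cl2, 0 °C
Reagents that add atoms: none
Why: Acylation of the primary C15 hydroxyl is selective because the tertiary C8 hydroxyl is hindered and unreactive at 0 °C.

**Compound list**
1 | (S)-citronellol, (3S)-3,7-dimethyloct-6-en-1-ol | C[C@H](CCO)CCC=C(C)C | starting material
2 | benzyl (S)-citronellyl ether | C[C@H](CCOCc1ccccc1)CCC=C(C)C | intermediate
3 | methacrolein | C=C(C)C=O | starting material
4 | (2E,6S)-8-(benzyloxy)-2,6-dimethyloct-2-enal | C[C@H](CCOCc1ccccc1)CC/C=C(/C=O)C | intermediate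
5 | methyl vinyl ketone | CC(=O)C=C | starting material
6 | 2-(triisopropylsilyloxy)buta-1,3-diene | C=CC(=C)O[Si](C(C)C)(C(C)C)C(C)C | intermediate
7 | (1S,6S)-6-[(3S)-5-(benzyloxy)-3-methylpentyl]-1-methyl-4-(triisopropylsilyloxy)cyclohex-3-ene-1-carbaldehyde | C[C@H](CCOCc1ccccc1)CC[C@@H]1[C@@](C)(C=O)CC=C(O[Si](C(C)C)(C(C)C)C(C)C)C1 | intermediate
8 | (1R,6S)-6-[(3S)-5-(benzyloxy)-3-methylpentyl]-1-methyl-4-oxocyclohex-2-ene-1-carbaldehyde | C[C@H](CCOCc1ccccc1)CC[C@@H]1[C@@](C)(C=O)C=CC(=O)C1 | intermediate
9 | (4R,5S)-5-[(3S)-5-(benzyloxy)-3-methylpentyl]-4-(dimethoxymethyl)-4-methylcyclohex-2-en-1-one | C[C@H](CCOCc1ccccc1)CC[C@@H]1[C@@](C)(C(OC)OC)C=CC(=O)C1 | intermediate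
10 | lithium α′-enolate of 9 | C[C@H](CCOCc1ccccc1)CC[C@@H]1[C@@](C)(C(OC)OC)C=CC([O-])=C1.[Li+] | intermediate
11 | (4S,5S,6S)-5-[(3S)-5-(benzyloxy)-3-methylpentyl]-4-(dimethoxymethyl)-4,6-dimethylcyclohex-2-en-1-one (major C6 epimer) | C[C@H](CCOCc1ccccc1)CC[C@@H]1[C@@](C)(C(OC)OC)C=CC(=O)[C@H]1C | intermediate
12 | potassium α′-enolate of 11 | C[C@H](CCOCc1ccccc1)CC[C@@H]1[C@@](C)(C(OC)OC)C=CC([O-])=C1C.[K+] | intermediate
13 | (4S,5R,6S)-5-[(3S)-5-(benzyloxy)-3-methylpentyl]-4-(dimethoxymethyl)-6-hydroxy-4,6-dimethylcyclohex-2-en-1-one | C[C@H](CCOCc1ccccc1)CC[C@@H]1[C@@](C)(C(OC)OC)C=CC(=O)[C@@]1(C)O | intermediate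
14 | (1S,2S,5S,6R)-6-[(3S)-5-(benzyloxy)-3-methylpentyl]-5-(dimethoxymethyl)-1,5-dimethylcyclohex-3-ene-1,2-diol | C[C@H](CCOCc1ccccc1)CC[C@@H]1[C@@](C)(C(OC)OC)C=C[C@H](O)[C@@]1(C)O | intermediate
15 | 2-methylpropanoyl chloride | CC(C)C(=O)Cl | starting material
16 | (1S,4S,5R,6S)-5-[(3S)-5-(benzyloxy)-3-methylpentyl]-4-(dimethoxymethyl)-6-hydroxy-4,6-dimethylcyclohex-2-en-1-yl 2-methylpropanoate | C[C@H](CCOCc1ccccc1)CC[C@@H]1[C@@](C)(C(OC)OC)C=C[C@H](OC(=O)C(C)C)[C@@]1(C)O | intermediate
17 | bis-silyl ketene acetal of 16 (C8 trimethylsilyl ether) | C[C@H](CCOCc1ccccc1)CC[C@@H]1[C@@](C)(C(OC)OC)C=C[C@H](OC(O[Si](C)(C)C)=C(C)C)[C@@]1(C)O[Si](C)(C)C | intermediate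
18 | rearranged trimethylsilyl ester (C8 trimethylsilyl ether, C1 dimethyl acetal) | C[C@H](CCOCc1ccccc1)CC[C@@H]1[C@@](C)(C(OC)OC)[C@H](C(C)(C)C(=O)O[Si](C)(C)C)C=C[C@@]1(C)O[Si](C)(C)C | intermediate
19 | 2-[(1R,4R,5R,6S)-5-[(3S)-5-(benzyloxy)-3-methylpentyl]-6-formyl-4-hydroxy-4,6-dimethylcyclohex-2-en-1-yl]-2-methylpropanoic acid | C[C@H](CCOCc1ccccc1)CC[C@@H]1[C@@](C)(C=O)[C@H](C(C)(C)C(=O)O)C=C[C@@]1(C)O | intermediate
20 | vinyltriphenylphosphonium bromide | C=C[P+](c1ccccc1)(c1ccccc1)c1ccccc1.[Br-] | starting material
21 | phosphonium ylide from radical addition and reduction (C2 ylide carbon, C1 formyl still free) | C[C@H](CCOCc1ccccc1)CC[C@@H]1[C@@](C)(C=O)[C@H](C(C)(C)CC=P(c2ccccc2)(c2ccccc2)c2ccccc2)C=C[C@@]1(C)O | intermediate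
22 | (1R,2R,4aS,8aS)-1-[(3S)-5-(benzyloxy)-3-methylpentyl]-2,5,5,8a-tetramethyl-1,2,4a,5,6,8a-hexahydronaphthalen-2-ol | C[C@H](CCOCc1ccccc1)CC[C@@H]1[C@@]2(C)C=CCC(C)(C)[C@@H]2C=C[C@@]1(C)O | intermediate
23 | (1R,2R,4aS,8aS)-1-[(3S)-5-hydroxy-3-methylpentyl]-2,5,5,8a-tetramethyldecahydronaphthalen-2-ol, (13S)-labdane-8α,15-diol | C[C@H](CCO)CC[C@@H]1[C@@]2(C)CCCC(C)(C)[C@@H]2CC[C@@]1(C)O | intermediate
24 | 3-phenylpropanoyl chloride | O=C(Cl)CCc1ccccc1 | starting material
25 | (3S)-5-[(1R,2R,4aS,8aS)-2-hydroxy-2,5,5,8a-tetramethyldecahydronaphthalen-1-yl]-3-methylpentyl 3-phenylpropanoate | C[C@H](CCOC(=O)CCc1ccccc1)CC[C@@H]1[C@@]2(C)CCCC(C)(C)[C@@H]2CC[C@@]1(C)O | target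

**Step count**
Total: 14 steps. Longest linear sequence: 13 steps (1 → 25 through steps 1, 2 and 4–14; step 3 is a one-step branch).

**Steps most likely to fail**

Step 12 (the proposed new method). The radical–polar crossover may stall in three ways. The tertiary radical may be quenched by hydrogen abstraction or rearrange through the homoallyl/cyclopropylcarbinyl manifold before it meets the acceptor. The ylide may be protonated faster than it closes the ring. Ring–chain tautomerism between the C8 hydroxyl and the C1 formyl group may keep the aldehyde masked as a bridged lactol. The fallback uses known chemistry, sets out from 19 and returns at 22. The same carboxylate undergoes the established photoredox decarboxylative Giese addition to phenyl vinyl sulfone (4CzIPN, Cs2CO3, blue light), which should give the sulfone aldehyde F1. LiN(iPr)2 (2.2 equiv, the first equivalent being taken up by the C8 hydroxyl) then forms the α-sulfonyl carbanion, which adds to the tethered formyl group. Benzoyl chloride (1 equiv, −78 °C) traps the secondary alkoxide as the β-benzoyloxy sulfone F2 (mixture at C1/C2, of no consequence), the tertiary C8 alkoxide being too hindered to acylate. SmI2 in THF/DMPU then performs the Julia reductive elimination to 22.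

Step 4. The trisubstituted enal may cycloadd sluggishly, and the catalyst may discriminate the enal faces poorly, which would give ring diastereomers with respect to C13 that are hard to separate. The fallback replaces catalyst control by auxiliary control, sets out from 4 and returns at 8. 4-Methoxybut-3-en-2-one is condensed with one enantiomer of trans-2,5-diphenylpyrrolidine to the vinylogous amide F3, which is O-silylated (KN(SiMe3)2, tBuMe2SiCl) to the C2-symmetric aminosilyloxydiene F4. Thermal cycloaddition of F4 with 4 should give the cycloadduct F5 (endo isomer drawn). Aqueous HF in MeCN then expels the auxiliary and the silyl group to give enone aldehyde 8 directly, so step 5 is not needed. The hand of the auxiliary is selected by the same facial criterion as in the assumption above.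

Step 11. The sigmatropic shift may be slowed by steric compression between the two quaternary neighbours (C8 and C10), leaving time for acyl migration to the neighbouring tertiary alkoxide or for fragmentation of the ketene acetal. The fallback replaces the sigmatropic C–C bond formation by a directed allylic substitution and the acid radical precursor by an alkene; it sets out from 14 and returns at 22. Diol 14 and phenyl isocyanate give the N-phenylcarbamate F6. Deprotonation (MeLi), CuI and isopropenyllithium should deliver the isopropenyl group syn-SN2′ to C5 on the β face, giving the isopropenyl acetal F7. Iron-hydride hydrogen-atom transfer (Fe(acac)3, PhSiH3, EtOH, 60 °C) to the 1,1-disubstituted alkene generates the same tertiary C4 radical, which is trapped by phenyl vinyl sulfone (reductive olefin coupling) to give the sulfone acetal F8. Aqueous acetic acid frees the aldehyde to give the sulfone aldehyde F1, which continues through the β-benzoyloxy sulfone F2 to 22 as described for step 12.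

**Further compounds**
F1 | step 12 | sulfone aldehyde, 2-methyl-4-(phenylsulfonyl)butan-2-yl group at C5 and formyl at C10 of ring B | C[C@H](CCOCc1ccccc1)CC[C@@H]1[C@@](C)(C=O)[C@H](C(C)(C)CCS(=O)(=O)c2ccccc2)C=C[C@@]1(C)O
F2 | step 12 | β-benzoyloxy sulfone, ring A closed, benzoate at C1 and phenylsulfonyl at C2 (C1/C2 mixture) | C[C@H](CCOCc1ccccc1)CC[C@@H]1[C@@]2(C)C(OC(=O)c3ccccc3)C(S(=O)(=O)c3ccccc3)CC(C)(C)[C@@H]2C=C[C@@]1(C)O
F3 | step 4 | (E)-4-(trans-2,5-diphenylpyrrolidin-1-yl)but-3-en-2-one (hand of the auxiliary not drawn in F3–F5) | CC(=O)/C=C/N1C(c2ccccc2)CCC1c1ccccc1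
F4 | step 4 | (E)-1-(trans-2,5-diphenylpyrrolidin-1-yl)-3-(tert-butyldimethylsilyloxy)buta-1,3-diene | C=C(O[Si](C)(C)C(C)(C)C)/C=C/N1C(c2ccccc2)CCC1c1ccccc1
F5 | step 4 | aminosilyloxy cycloadduct of 4 and F4 (endo) | C[C@H](CCOCc1ccccc1)CC[C@@H]1[C@@](C)(C=O)[C@@H](N2C(c3ccccc3)CCC2c2ccccc2)C=C(O[Si](C)(C)C(C)(C)C)C1
F6 | step 11 | N-phenylcarbamate of 14 at the C7 hydroxyl | C[C@H](CCOCc1ccccc1)CC[C@@H]1[C@@](C)(C(OC)OC)C=C[C@H](OC(=O)Nc2ccccc2)[C@@]1(C)O
F7 | step 11 | C5β-isopropenyl acetal, alkene at C6=C7 | C[C@H](CCOCc1ccccc1)CC[C@@H]1[C@@](C)(C(OC)OC)[C@H](C(C)=C)C=C[C@@]1(C)O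
F8 | step 11 | sulfone acetal, 2-methyl-4-(phenylsulfonyl)butan-2-yl group at C5 | C[C@H](CCOCc1ccccc1)CC[C@@H]1[C@@](C)(C(OC)OC)[C@H](C(C)(C)CCS(=O)(=O)c2ccccc2)C=C[C@@]1(C)O
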